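The route rests on cutting the bond between C1''' of the p-phenylene ring and C2'' of the genkwanin pyranone (ring C''). C2'' stands at the carboxyl oxidation level, and O1'' and the 5''-OH are the two homotopic hydroxyls of a symmetric ring A''. Ring C'' is therefore assembled in one operation from three components: aryl bromide 7 (the complete, benzyl-protected 8-aryloxyacacetin half), carbon monoxide (the future C2'') and 2',6'-dihydroxy-4'-methoxyacetophenone. A Pd-catalysed carbonylative aroylation/Baker–Venkataraman/cyclodehydration cascade forms C1'''–C2'', C2''–C3'' and C2''–O1''. The precursor contains no second chromone. Bromide 7 comes from acacetin by C8 iodination, borylation–oxidation and iodonium O-arylation.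

Key step: step 5

Remark on the chemistry: the target has no stereocentre, and its diaryl ether and aryl–chromone axes rotate freely. It is therefore achiral and the route needs no stereocontrol. Locants: unprimed = acacetin chromone, ' = its anisyl ring, '' = genkwanin chromone, ''' = p-phenylene ring.

Step 1
Reactants: 1 acacetin (5,7-dihydroxy-2-(4-methoxyphenyl)-4H-chromen-4-one)
Product: 2 5,7-bis(benzyloxy)-2-(4-methoxyphenyl)-4H-chromen-4-one
Conditions: BnBr (3 equiv), K2CO3, DMF, 80 °C
Reagents that add atoms: benzyl bromide, BrCc1ccccc1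
Why: Williamson ether synthesis: the acidic 7-OH is alkylated first and excess benzyl bromide in hot DMF also overcomes the hydrogen bond of the chelated 5-OH, so that no acidic proton is left for the later base- and Pd-mediated steps.

Step 2
Reactants: 2 5,7-bis(benzyloxy)-2-(4-methoxyphenyl)-4H-chromen-4-one
Product: 3 5,7-bis(benzyloxy)-8-iodo-2-(4-methoxyphenyl)-4H-chromen-4-one
Conditions: NIS (1.05 equiv), cat. TFA, MeCN–CH2Cl2, 0 °C to rt
Reagents that add atoms: N-iodosuccinimide, O=C1CCC(=O)N1I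
Why: Electrophilic aromatic iodination: ring A, activated by three oxygen substituents, outcompetes the anisyl ring that is deactivated by conjugation with the pyranone, and in fully O-alkylated 5,7-dioxygenated flavones attack goes to C8 rather than to C6, which is buried between two benzyloxy groups.

Step 3
Reactants: 3 5,7-bis(benzyloxy)-8-iodo-2-(4-methoxyphenyl)-4H-chromen-4-one
Product: 5 5,7-bis(benzyloxy)-8-hydroxy-2-(4-methoxyphenyl)-4H-chromen-4-one, via C8 pinacol boronate 4 (not isolated)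
Conditions: HBpin, PdCl2(MeCN)2 (cat.), SPhos (cat.), Et3N, dioxane, 80 °C; then 30% H2O2, aq. NaOH, THF, 0 °C
Reagents that add atoms: pinacolborane, [H]B1OC(C)(C)C(C)(C)O1 (boron group of 4 only); hydrogen peroxide, OO
Why: Pd-catalysed Miyaura-type borylation with pinacolborane under a bulky biarylphosphine, a system suited to doubly ortho-substituted electron-rich aryl halides, is followed by ipso-oxidation of the C–B bond (1,2-aryl shift from boron to oxygen), which fixes the oxygen exactly at C8.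

Step 4
Reactants: 5 5,7-bis(benzyloxy)-8-hydroxy-2-(4-methoxyphenyl)-4H-chromen-4-one; 6 bis(4-bromophenyl)iodonium trifluoromethanesulfonate
Product: 7 5,7-bis(benzyloxy)-8-(4-bromophenoxy)-2-(4-methoxyphenyl)-4H-chromen-4-one
Conditions: t-BuOK (1.05 equiv), THF, 0 °C; then 6, 40 °C, argon
Reagents that add atoms: none
Why: Metal-free O-arylation with a diaryliodonium salt (ligand exchange at iodine(III), then ligand coupling) tolerates doubly ortho-flanked phenoxides, the symmetric salt can transfer only a 4-bromophenyl group, and without a transition metal the C–Br bond stays intact.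

Step 5
Reactants: 7 5,7-bis(benzyloxy)-8-(4-bromophenoxy)-2-(4-methoxyphenyl)-4H-chromen-4-one; 8 2',6'-dihydroxy-4'-methoxyacetophenone; 9 carbon monoxide
Product: 12 5,7-bis(benzyloxy)-8-[4-(5-hydroxy-7-methoxy-4-oxo-4H-chromen-2-yl)phenoxy]-2-(4-methoxyphenyl)-4H-chromen-4-one, via aryl ester 10 (not isolated), via 1,3-diketone 11 (not isolated)
Conditions: CO (10 bar), Pd(OAc)2 (cat.), dppb (cat.), DBU (4 equiv), 8 (2 equiv), DMF, 120 °C
Reagents that add atoms: none
Why: Pd(0) inserts into the C–Br bond of 7 and CO insertion creates the C1'''–C2'' bond as an aroyl–Pd species, which the DBU phenoxide of 8 captures to give ester 10; DBU then enolises the acetyl group, a Baker–Venkataraman O-to-C acyl shift gives diketone 11 (C2''–C3'' bond), and a phenol oxygen adds to the aroyl carbonyl with loss of water (C2''–O1'' bond). The closest known reaction type is the Pd-catalysed carbonylative flavone synthesis from aryl bromides, CO and 2-hydroxyacetophenones, the carbonylative form of the one-pot DBU Baker–Venkataraman procedure. Ring C'' closes by 6-exo-trig hemiketalisation at C2'' followed by E1cB dehydration to the 4-pyranone. No stereocentre is formed. The step needs one direction of ring closure and mono-aroylation: the two hydroxyls of 8 are homotopic, so either gives the 5''-hydroxy-7''-methoxy pattern and the unused one ends as the chelated 5''-OH without protection, while excess 8 holds back double aroylation and 3-aroylflavone formation. Bromide 7 carries no acidic proton, its 5-O-benzyl group blocks base-induced opening and reclosure of ring C that would move the aryloxy group from C8 to C6, and CO pressure suppresses direct C–O coupling and ketone α-arylation.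

Step 6
Reactants: 12 5,7-bis(benzyloxy)-8-[4-(5-hydroxy-7-methoxy-4-oxo-4H-chromen-2-yl)phenoxy]-2-(4-methoxyphenyl)-4H-chromen-4-one
Product: 13 5,7-dihydroxy-8-[4-(5-hydroxy-7-methoxy-4-oxo-4H-chromen-2-yl)phenoxy]-2-(4-methoxyphenyl)-4H-chromen-4-one (CNP0124888.0)
Conditions: H2 (1 atm), 10% Pd/C, THF–MeOH, rt
Reagents that add atoms: none
Why: Catalytic hydrogenolysis of the two benzyl aryl ethers under neutral conditions leaves the methyl ethers, the diaryl ether and both chromone C2=C3 bonds untouched and avoids the acid that could trigger a Wessely–Moser rearrangement of the 8-aryloxy-5,7-dihydroxy ring A.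

Compound list
1 | acacetin | COc1ccc(cc1)-c1cc(=O)c2c(O)cc(O)cc2o1 | starting material
2 | 5,7-bis(benzyloxy)-2-(4-methoxyphenyl)-4H-chromen-4-one | COc1ccc(cc1)-c1cc(=O)c2c(OCc3ccccc3)cc(OCc3ccccc3)cc2o1 | intermediate
3 | 5,7-bis(benzyloxy)-8-iodo-2-(4-methoxyphenyl)-4H-chromen-4-one | COc1ccc(cc1)-c1cc(=O)c2c(OCc3ccccc3)cc(OCc3ccccc3)c(I)c2o1 | intermediate
4 | 5,7-bis(benzyloxy)-2-(4-methoxyphenyl)-8-(4,4,5,5-tetramethyl-1,3,2-dioxaborolan-2-yl)-4H-chromen-4-one | COc1ccc(cc1)-c1cc(=O)c2c(OCc3ccccc3)cc(OCc3ccccc3)c(B3OC(C)(C)C(C)(C)O3)c2o1 | intermediate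
5 | 5,7-bis(benzyloxy)-8-hydroxy-2-(4-methoxyphenyl)-4H-chromen-4-one | COc1ccc(cc1)-c1cc(=O)c2c(OCc3ccccc3)cc(OCc3ccccc3)c(O)c2o1 | intermediate
6 | bis(4-bromophenyl)iodonium trifluoromethanesulfonate | Brc1ccc(cc1)[I+]c1ccc(Br)cc1.[O-]S(=O)(=O)C(F)(F)F | starting material
7 | 5,7-bis(benzyloxy)-8-(4-bromophenoxy)-2-(4-methoxyphenyl)-4H-chromen-4-one | COc1ccc(cc1)-c1cc(=O)c2c(OCc3ccccc3)cc(OCc3ccccc3)c(Oc3ccc(Br)cc3)c2o1 | intermediate
8 | 2',6'-dihydroxy-4'-methoxyacetophenone | CC(=O)c1c(O)cc(OC)cc1O | starting material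
9 | carbon monoxide | [C-]#[O+] | starting material
10 | 2-acetyl-3-hydroxy-5-methoxyphenyl 4-{[5,7-bis(benzyloxy)-2-(4-methoxyphenyl)-4-oxo-4H-chromen-8-yl]oxy}benzoate | COc1ccc(cc1)-c1cc(=O)c2c(OCc3ccccc3)cc(OCc3ccccc3)c(Oc3ccc(cc3)C(=O)Oc3cc(OC)cc(O)c3C(C)=O)c2o1 | intermediate
11 | 1-(4-{[5,7-bis(benzyloxy)-2-(4-methoxyphenyl)-4-oxo-4H-chromen-8-yl]oxy}phenyl)-3-(2,6-dihydroxy-4-methoxyphenyl)propane-1,3-dione | COc1ccc(cc1)-c1cc(=O)c2c(OCc3ccccc3)cc(OCc3ccccc3)c(Oc3ccc(cc3)C(=O)CC(=O)c3c(O)cc(OC)cc3O)c2o1 | intermediate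
12 | 5,7-bis(benzyloxy)-8-[4-(5-hydroxy-7-methoxy-4-oxo-4H-chromen-2-yl)phenoxy]-2-(4-methoxyphenyl)-4H-chromen-4-one | COc1ccc(cc1)-c1cc(=O)c2c(OCc3ccccc3)cc(OCc3ccccc3)c(Oc3ccc(cc3)-c3cc(=O)c4c(O)cc(OC)cc4o3)c2o1 | intermediate
13 | 5,7-dihydroxy-8-[4-(5-hydroxy-7-methoxy-4-oxo-4H-chromen-2-yl)phenoxy]-2-(4-methoxyphenyl)-4H-chromen-4-one (CNP0124888.0, achiral) | COc1ccc(-c2cc(=O)c3c(O)cc(O)c(Oc4ccc(-c5cc(=O)c6c(O)cc(OC)cc6o5)cc4)c3o2)cc1 | target

Total step count: 6. Longest linear sequence: 6 steps (1 to 13); compounds 6, 8 and 9 are purchased.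

Steps most likely to fail

Step 5. Chelation of palladium by the β-diketonate and polyphenolate species could deactivate the catalyst. The cascade could also stall at the acyl-transfer stage, or a second aroylation could occur. The fallback makes the same C1'''–C2'' bond by conjugate arylation of a preformed chromone. It sets out from 7 (and 8) and comes back at 12.
- Bromide 7 would be borylated with tetrahydroxydiboron (XPhos-Pd-G2, KOAc, EtOH–THF, 80 °C) to the arylboronic acid F1.
- In parallel, 8 would be condensed with DMF dimethyl acetal (toluene, 80 °C) to the enaminone F2.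
- The enaminone would be closed with HCl in CH2Cl2 to 5-hydroxy-7-methoxychromone F3.
- Pd(II)-catalysed conjugate addition of the boronic acid to the chromone (Pd(TFA)2, 2,2'-bipyridine, AcOH–THF–H2O, 60 °C) should give the racemic flavanone F4.
- Dehydrogenation with DDQ in dioxane under reflux erases its stereocentre and delivers 12.

Step 3. Protodeiodination could outrun borylation at the doubly ortho-substituted C8, and the electron-rich phenol could be over-oxidised. The fallback introduces the C8 oxygen by oxidation of a phenolate instead of cross-coupling. It sets out from 1 and comes back at 7.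
- Selective alkylation of the acidic 7-OH (BnBr 1.1 equiv, K2CO3, acetone, reflux) would give 7-O-benzylacacetin F5.
- Elbs persulfate oxidation (K2S2O8, aq. KOH–pyridine, rt) attacks para to the free 5-OH, which is C8, to give the potassium aryl sulfate F6.
- Hot dilute HCl would hydrolyse the sulfate to the 5,8-quinol F7.
- The non-chelated 8-OH would be arylated selectively with 6 (t-BuOK 1 equiv, THF, argon) to the 5-hydroxy bromide F8.
- Forced benzylation of the chelated 5-OH (BnBr, K2CO3, DMF, 80 °C) gives 7.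

Step 4. Ligand coupling at the doubly flanked phenoxide could be slow, and electron transfer from the electron-rich phenoxide to iodine(III) could decompose the salt. The fallback builds the ether by nucleophilic aromatic substitution and installs the bromine afterwards. It sets out from 5 and comes back at 7.
- Phenol 5 with 1-fluoro-4-nitrobenzene (K2CO3, DMF, 80 °C) would give the nitro ether F9.
- Reduction with Fe and NH4Cl in aqueous EtOH spares the benzyl ethers and gives the aniline F10.
- Diazotisation (t-BuONO, BF3·OEt2, THF, −15 °C) gives the diazonium tetrafluoroborate F11.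
- A catalytic Sandmeyer bromination (KBr, cat. CuBr/CuBr2, 1,10-phenanthroline, MeCN, rt) gives 7.

Further compounds
F1 | step 5 | 4-{[5,7-bis(benzyloxy)-2-(4-methoxyphenyl)-4-oxo-4H-chromen-8-yl]oxy}phenylboronic acid | COc1ccc(cc1)-c1cc(=O)c2c(OCc3ccccc3)cc(OCc3ccccc3)c(Oc3ccc(cc3)B(O)O)c2o1
F2 | step 5 | (E)-1-(2,6-dihydroxy-4-methoxyphenyl)-3-(dimethylamino)prop-2-en-1-one | CN(C)/C=C/C(=O)c1c(O)cc(OC)cc1O
F3 | step 5 | 5-hydroxy-7-methoxy-4H-chromen-4-one | COc1cc(O)c2c(=O)ccoc2c1
F4 | step 5 | racemic 5,7-bis(benzyloxy)-8-[4-(5-hydroxy-7-methoxy-4-oxochroman-2-yl)phenoxy]-2-(4-methoxyphenyl)-4H-chromen-4-one | COc1ccc(cc1)-c1cc(=O)c2c(OCc3ccccc3)cc(OCc3ccccc3)c(Oc3ccc(cc3)C3CC(=O)c4c(O)cc(OC)cc4O3)c2o1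
F5 | step 3 | 7-(benzyloxy)-5-hydroxy-2-(4-methoxyphenyl)-4H-chromen-4-one | COc1ccc(cc1)-c1cc(=O)c2c(O)cc(OCc3ccccc3)cc2o1
F6 | step 3 | potassium 7-(benzyloxy)-5-hydroxy-2-(4-methoxyphenyl)-4-oxo-4H-chromen-8-yl sulfate | COc1ccc(cc1)-c1cc(=O)c2c(O)cc(OCc3ccccc3)c(OS(=O)(=O)[O-])c2o1.[K+]
F7 | step 3 | 7-(benzyloxy)-5,8-dihydroxy-2-(4-methoxyphenyl)-4H-chromen-4-one | COc1ccc(cc1)-c1cc(=O)c2c(O)cc(OCc3ccccc3)c(O)c2o1
F8 | step 3 | 7-(benzyloxy)-8-(4-bromophenoxy)-5-hydroxy-2-(4-methoxyphenyl)-4H-chromen-4-one | COc1ccc(cc1)-c1cc(=O)c2c(O)cc(OCc3ccccc3)c(Oc3ccc(Br)cc3)c2o1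
F9 | step 4 | 5,7-bis(benzyloxy)-2-(4-methoxyphenyl)-8-(4-nitrophenoxy)-4H-chromen-4-one | COc1ccc(cc1)-c1cc(=O)c2c(OCc3ccccc3)cc(OCc3ccccc3)c(Oc3ccc(cc3)[N+](=O)[O-])c2o1
F10 | step 4 | 8-(4-aminophenoxy)-5,7-bis(benzyloxy)-2-(4-methoxyphenyl)-4H-chromen-4-one | COc1ccc(cc1)-c1cc(=O)c2c(OCc3ccccc3)cc(OCc3ccccc3)c(Oc3ccc(N)cc3)c2o1
F11 | step 4 | 4-{[5,7-bis(benzyloxy)-2-(4-methoxyphenyl)-4-oxo-4H-chromen-8-yl]oxy}benzenediazonium tetrafluoroborate | COc1ccc(cc1)-c1cc(=O)c2c(OCc3ccccc3)cc(OCc3ccccc3)c(Oc3ccc(cc3)[N+]#N)c2o1.F[B-](F)(F)F
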